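At the reading time of 4.0 d, I had to say how much isomer of the product stood in south-east, south-west and east.

| flask | starting material | second substrate | protic impurity | enzyme | remark | time |
|---|---|---|---|---|---|---|
| theta | 20 mM | 10 mM | 6 mM | 13 µM | run made earlier |  |
| zeta | 20 mM | 10 mM | 6 mM | 6.5 µM | run made earlier |  |
| gamma | 20 mM | 10 mM | 6 mM | 26 µM | run made earlier |  |
| alpha | 20 mM | 15 mM | 6 mM | 13 µM | run made earlier |  |
| south-east | 20 mM | 10.0 mM | 6.00 mM | 13 µM | everything together at the start | 4.0 d |
| south-west | 20 mM | 10.0 mM (fed, over 20 h) | 6.00 mM | 13 µM | all else is in the flask from the start; the feed brings no volume worth counting | 4.0 d |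
| east | 20 mM (fed, over 20 h) | 10.0 mM | 6.00 mM | 13 µM | all else is in the flask from the start; the feed brings no volume worth counting | 4.0 d |

| run | time / d | isomer of the product / % | target / % |
|---|---|---|---|
| theta | 0.417 | 1.2 | 38.9 |
| theta | 0.833 | 6.2 | 54.0 |
| theta | 1.25 | 22.4 | 47.6 |
| theta | 1.67 | 35.4 | 35.2 |
| theta | 2.08 | 44.7 | 26.3 |
| theta | 2.50 | 51.2 | 19.9 |
| zeta | 0.208 | 0 | 16.4 |
| zeta | 0.625 | 0.8 | 32.9 |
| zeta | 1.04 | 0.5 | 42.6 |
| zeta | 1.67 | 7.9 | 49.5 |
| zeta | 2.50 | 21.4 | 49.1 |
| zeta | 3.00 | 30.1 | 40.8 |
| gamma | 0.500 | 11.1 | 55.2 |
| gamma | 1.04 | 46.2 | 25.4 |
| gamma | 1.67 | 58.2 | 11.4 |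
| gamma | 2.00 | 63.2 | 8.7 |
| gamma | 2.50 | 65.2 | 5.3 |
| gamma | 3.00 | 65.4 | 6.2 |
| alpha | 0.250 | 1.3 | 19.4 |
| alpha | 0.500 | 0.1 | 26.9 |
| alpha | 0.833 | 1.7 | 34.6 |
| alpha | 1.67 | 2.3 | 46.3 |
| alpha | 3.00 | 10.7 | 53.5 |

(readings scatter by 1 percentage point)

* the flask with the highest amount of isomer of the product, in percent of the starting material charged ("all alike" if they lie within 1.5 percentage points) (south-east / south-west / east / all alike)
* final isomer of the product, as a percentage of the starting material charged, in south-east
* final isomer of the product, as a percentage of the starting material charged, in south-west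
* final isomer of the product, as a percentage of the starting material charged, in east

- the earlier runs were read with a standard deviation of 1 percentage point
- on the list of suspects stand: second substrate + enzyme <-> complex B; target + enzyme <-> isomer of the product + enzyme; starting material + protic impurity -> quenched substrate; starting material + enzyme <-> complex A; complex B -> enzyme + second product; 2 complex B -> spent catalyst; complex A -> enzyme + target

I treated the target as a small correction to the isomer. The last two gamma readings gave 91.9% as the settled share, which is isomer divided by isomer plus target once the pair stops moving (thermodynamic control). One protic impurity takes one starting material, so a complete quench takes 30.0% of the charge, and the pair read 71.6% late in gamma, close to the remainder. My rule was that, once the pair has settled, isomer equals settled share times the unquenched part of the charge. For south-east and east, assuming a complete quench and a settled pair, that gave 64.3%. For south-west, the quenched part was open, so I placed its isomer between 64.3% and 91.9%.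

The forecast gave 62% for south-east, 64.5% for south-west and 28% for east, with south-west on top, reasoning of south-west “so the enzyme survives and reaches equilibrium”.

The flasks gave 61.8% in south-east, 84.1% in south-west and 61.1% in east, so south-west stood highest.

    second substrate + enzyme ⇌ complex B (K = 7400 /M, k = 7810 /M/min)
    target + enzyme ⇌ isomer of the product + enzyme, rate k2*[enzyme]*[target] forward; the back reaction follows from the equilibrium constant (K = 15.1, k = 367 /M/min)
    starting material + protic impurity → quenched substrate (k = 0.774 /M/min)
    starting material + enzyme ⇌ complex A (K = 25.1 /M, k = 32700 /M/min)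
    complex B → enzyme + second product (k = 2.56 /min)
    2 complex B → spent catalyst (k = 321 /M/min)
    complex A → enzyme + target (k = 162 /min)

South-east ended 2.5 percentage points below my figure, with target still at 8.26%. Quenched substrate reached 10.4% in south-west against 30.0% in south-east, and south-west kept 65% of its protic impurity. The settled share on the unquenched part of south-west gives 82.3%, beside the flask's 84.1%.

A neighbour of south-west, charged with 10 mM of protic impurity, held 16.3% quenched substrate, so the settled share gives 76.9%. That flask gave 78.5%.

The readings were generated by integration on assumed constants, noise included.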